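The numbers in the tables are calculated for substances that don't exist; noise was put on by code.

I had no value for any rate constant of this flask, but the asked share needs one combination of them. The zeta run is the same flask, followed so far.

- zeta: starting material 0.14 M; catalyst 0.5 mol%; the very flask that is asked about, followed so far
- flask: starting material 0.14 M; catalyst 0.5 mol%; time 15 d

zeta run (percent of the starting material charged)

| time / d | isomer of the product / % | target / % |
|---|---|---|
| 0.500 | 41 | 3 |
| 1.04 | 56 | 5 |
| 1.67 | 62 | 4 |
| 2.08 | 63 | 4 |
| 2.50 | 66 | 0 |
| 3.00 | 70 | 3 |

(readings scatter by 2 percentage points)

1. share of isomer of the product in isomer of the product plus target at 15 min
2. share of isomer of the product in isomer of the product plus target at 15 d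

- steps under discussion: starting material <-> other conformer; starting material + catalyst -> catalyst + target; catalyst + other conformer -> catalyst + isomer of the product; starting material <-> dormant form

Isomer of the product forms from the other conformer and target forms from starting material. Each step is written with one catalyst as a reactant, so I took each rate as first order in [catalyst], and [catalyst] cancels from their quotient:

d[isomer of the product]/d[target] = k_Q[other conformer] / (k_P[starting material])

If the exchange keeps [other conformer]/[starting material] at an equilibrium value K, the quotient is a constant, k_Q K/k_P. The dormant form then moves the time at which product appears, but not the quotient. I read this constant from the zeta run as the selectivity factor S, the isomer of the product made per target made, summing the readings of each: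

S = 358% / 19.0% = 18.8

share = S/(1+S) = 95.0%

Each target reading carries 2 percentage points on a value like 4%, so S is a loose reading. I committed to this share at both 15 min and 15 d, though 15 min lies before the first reading at 0.500 d, so the readings do not test the held exchange at that time.

The forecast gave 92% at 15 min, lower than my share, and 95% at 15 d, with the words "A constant ratio fits within error, as expected if both products drain the same pool."

The flask gave 93.6% at 15 min and 93.6% at 15 d.

    starting material ⇌ other conformer, settled at all times (K = 0.438)
    starting material + catalyst → catalyst + target (k = 0.00220 M⁻¹ s⁻¹)
    catalyst + other conformer → catalyst + isomer of the product (k = 0.0733 M⁻¹ s⁻¹)
    starting material ⇌ dormant form (K = 4.71, k = 1.43 × 10⁻⁵ s⁻¹)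

In this flask both products grew while starting material and other conformer were present, and at 1.50 d the dormant form stood at 29.1%. It then returned through starting material, falling to 3.61% at 15.0 d beside 89.8% isomer of the product, which S turns into 4.78% target where this flask held 6.15%. The neighbour flask charged with 0.035 M of starting material held 66.7% isomer of the product at 15.0 d, which S turns into 3.55% target, and that flask held 4.57%.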